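The target has an enemy in its own flask: the substrate, which eats it in the side step.

    substrate + reagent → open intermediate (k1 = 0.0092 /M/min, Ea1 = 76.0 kJ/mol)
    reagent + fresh partner → second intermediate (k2 = 0.036 /M/min, Ea2 = 65.0 kJ/mol)
    open intermediate + second intermediate → target (k3 = 0.017 /M/min, Ea3 = 49.0 kJ/mol)
    2 second intermediate → homo product (k4 = 0.0014 /M/min, Ea4 = 74.0 kJ/mol)
    solid partner ⇌ fresh partner, rate k5*(cs5 - [fresh partner]) while solid is left; crystals form when [fresh partner] > cs5 (cs5 = 24 mM, k5 = 0.0028 /min)
    substrate + target → side product (k6 = 0.0038 /M/min, Ea6 = 59.0 kJ/mol)
    (constants at 5 °C)

| flask | substrate | reagent | solid partner | temperature | time | remark |
|---|---|---|---|---|---|---|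
| south-west | 0.050 M | 0.0750 M (fed, over 3.0 d) | 0.100 M | 5 °C | 15 d | all else is in the flask from the start; the feed brings no volume worth counting |
| north-east | 0.050 M | 0.0750 M | 0.100 M |  | 15 d | everything together at the start at −35 °C, warmed to 5 °C at 3.0 d |
| west | 0.050 M (fed, over 3.0 d) | 0.0750 M | 0.100 M |  | 15 d | the addition at −35 °C, then warmed to 5 °C; the feed brings no volume worth counting |
| north-west | 0.050 M | 0.0750 M | 0.100 M | 5 °C | 15 d | everything together at the start |

- percentages count the substrate that a species holds: one side product counts as two
- two of one species on the left: rate k times its square, two consumed each time
- solid, in amounts per volume of the solution: solid partner
- the list of constants is for 5 °C, to be carried to other temperatures by the activation energies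
- at the start none of the solid partner is in solution

- the flask that comes out highest in share of target in target plus side product, or "all alike" when all lie within 1.5 percentage points (south-west / north-east / west / north-west / all alike)
- share of target in target plus side product at the end, south-west
- share of target in target plus side product at the end, north-east
- share of target in target plus side product at the end, west
- share of target in target plus side product at the end, north-west

I follow that loss with one quantity, the target clock: τ, the pseudo-first-order half-life of target under the side step, the natural logarithm of 2 over the side-step constant k times the substrate concentration. At the charged substrate and 5 °C, τ is 2.53 d, shorter than the time of 15 d.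

My worst version holds the substrate at its charge and makes the target at the start. Then 1.65% of the target survives, and since each side product counts double, the share is 0.832%.

My best version lets the reagent, the limiting reagent, split evenly between substrate and fresh partner, with each pair coupling at once. A target costs two reagent, and 0.0750 M is less than the 0.100 M a full conversion asks. So this version holds 0.03750 M of target beside 0.01250 M of substrate. Each turn of the side step removes one of each, so the excess of 0.0250 M is out of reach, and the share tends to 50.0%.

The real flask lies between, and the even split is what fails. Fresh partner at its solubility takes reagent 1.88 times as fast as the charged substrate does, so substrate gets about a third of the reagent. That is 0.0261 M, about half of the substrate charge. Target and substrate then stand nearly equal, 0.002115 M apart in my reckoning, so I let the pair fall together as a second-order decay to 0.008191 M each. The share comes to 19.6%. I commit to that figure for south-west, where slowly fed reagent meets dissolved partner. I set north-west above it, since there the whole reagent charge meets substrate from the start, while fresh partner, absent at first, approaches solubility on a time scale of 0.248 d, and I set the cold flasks between.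

The forecast gives 19% for south-west, 25% for north-east, 25% for west and 27% for north-west, with north-west highest, holding that “every share ends low”. The simulation gives 22.1%, 27.0%, 26.8% and 30.1% in that order, with north-west highest.

North-west ends with 13.0% of its substrate, so its clock at 15.0 d reads 19.5 d, longer than the 10.9 d of south-west. A neighbour of north-west charged with 0.12 M of substrate starts on a clock of 1.06 d, shorter than 2.53 d. It keeps 39.0% of its substrate at the end, and its share is 1.44%.

All constants belong to no real substance.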